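The route rests on cutting the five-membered ring of the indole at C3–C3a and N1–C7a. Because the C7 bromine sits on the benzene ring next to C7a, 1-bromo-2-iodobenzene carries exactly one ortho substituent and one ortho hydrogen; a palladium/norbornene annulation with N-tosylaziridine therefore alkylates that hydrogen-bearing carbon (future C3a) and aminates the iodine-bearing carbon (future C7a) in one operation, delivering the pyrroline ring with N1, C2 and C3 from the aziridine and the bromine already at C7. The precursors are the bought aryl dihalide and a freshly made sulfonyl aziridine. Dehydrogenation, two regiocontrolled brominations (C3 electrophilic, C2 by lithiation) and detosylation finish the synthesis.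

Key step: step 2

Remark: the target has no stereocentre; norbornene is regenerated in step 2 and is treated as a co-catalyst, and lithium diisopropylamide is used as a bought solution.

Step 1
Reactants: 1 2-aminoethanol; 2 p-toluenesulfonyl chloride (2.4 equiv)
Product: 5 N-tosylaziridine, via N-tosyl-2-aminoethanol 3 (not isolated), via N,O-ditosyl-2-aminoethanol 4 (not isolated)
Conditions: KOH (excess), H2O/CH2Cl2, rt, vigorous stirring; used soon after isolation
Reagents that add atoms: none
Why: N-sulfonylation, O-sulfonylation and intramolecular SN2 displacement of the tosylate by the sulfonamide anion (3-exo-tet, Wenker-type aziridine synthesis) run in one flask under biphasic hydroxide, a known one-pot conversion of unhindered 2-amino alcohols.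

Step 2
Reactants: 6 1-bromo-2-iodobenzene; 5 N-tosylaziridine (1.5 equiv)
Product: 7 7-bromo-1-tosylindoline
Conditions: Pd(OAc)2 (10 mol %), tri(2-furyl)phosphine (20 mol %), norbornene (1 equiv), Cs2CO3 (2.5 equiv), MeCN, 80 °C, Ar
Reagents that add atoms: none
Why: Zerovalent palladium inserts into the C–I bond of 6, norbornene undergoes carbopalladation, and C–H palladation at the only free ortho position gives an aryl–norbornyl palladacycle of divalent palladium. This palladacycle opens aziridine 5 at a CH2 carbon in an SN2-type oxidative addition to tetravalent palladium, and aryl–alkyl reductive elimination makes C3–C3a. With both ortho positions now substituted, norbornene is expelled by β-carbon elimination, leaving an arylpalladium sulfonamide of divalent palladium at the former C–I carbon. The five-membered ring (N1, C2, C3, C3a, C7a) then closes by intramolecular C–N reductive elimination from a six-membered azapalladacycle, an ipso amination of Buchwald–Hartwig type that forms N1–C7a. The closest known reaction type is the Catellani annulation of ortho-substituted aryl iodides with N-sulfonylaziridines to indolines, and no stereocentre is formed. The step needs chemoselective insertion into C–I over C–Br and a single site of alkylation; the weaker C–I bond, the hindered bromine, a mild tri(2-furyl)phosphine catalyst at moderate temperature and the lone ortho hydrogen secure both, while the bromine doubles as the ortho substituent that forces norbornene extrusion.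

Step 3
Reactants: 7 7-bromo-1-tosylindoline
Product: 8 7-bromo-1-tosylindole
Conditions: DDQ (2 equiv), 1,4-dioxane, reflux
Reagents that add atoms: none
Why: DDQ dehydrogenation (hydride abstraction at the benzylic C3, then loss of the C2 proton) should aromatise the five-membered ring, driven by the gain of indole aromaticity, while the sulfonamide and the aryl bromide are inert to the quinone.

Step 4
Reactants: 8 7-bromo-1-tosylindole
Product: 9 3,7-dibromo-1-tosylindole
Conditions: Br2 (1.1 equiv), CH2Cl2, 0 °C to rt; aq. Na2S2O3 work-up
Reagents that add atoms: bromine, BrBr
Why: Electrophilic aromatic bromination of an N-sulfonylindole goes to C3, the nucleophilic end of the enamide-like C2=C3 bond, while the N-tosyl group and the C7 bromine deactivate the benzene ring against a second substitution.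

Step 5
Reactants: 9 3,7-dibromo-1-tosylindole
Product: 11 2,3,7-tribromo-1-tosylindole, via 3,7-dibromo-2-lithio-1-tosylindole 10 (not isolated)
Conditions: lithium diisopropylamide (1.15 equiv), THF, −78 °C; then BrCCl2CCl2Br, −78 °C to rt
Reagents that add atoms: 1,2-dibromo-1,1,2,2-tetrachloroethane, BrC(Cl)(Cl)C(Cl)(Cl)Br
Why: Directed lithiation at C2, the most acidic C–H (flanked by the sulfonylated nitrogen and the C3 bromine), by an amide base that does not undergo bromine–lithium exchange, followed by electrophilic bromination of the aryllithium with a positive-bromine donor, is the established way to 2,3-dihalo-N-sulfonylindoles.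

Step 6
Reactants: 11 2,3,7-tribromo-1-tosylindole
Product: 12 2,3,7-tribromoindole
Conditions: Cs2CO3 (3 equiv), THF/MeOH 2:1, rt; neutral work-up, product stored cold and dark
Reagents that add atoms: none
Why: Nucleophilic N-desulfonylation by methoxide (sulfonyl transfer to methanol) should be fast because three bromines make the indolide a good leaving group, so the mild carbonate/methanol cleavage of N-tosylindoles suffices and the C–Br bonds stay untouched.

Compound list
1 | 2-aminoethanol | NCCO | starting material
2 | p-toluenesulfonyl chloride | Cc1ccc(cc1)S(Cl)(=O)=O | starting material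
3 | N-(2-hydroxyethyl)-4-methylbenzenesulfonamide (N-tosyl-2-aminoethanol) | Cc1ccc(cc1)S(=O)(=O)NCCO | intermediate (not isolated)
4 | 2-(4-methylphenylsulfonamido)ethyl 4-methylbenzenesulfonate (N,O-ditosyl-2-aminoethanol) | Cc1ccc(cc1)S(=O)(=O)NCCOS(=O)(=O)c1ccc(C)cc1 | intermediate (not isolated)
5 | N-tosylaziridine | Cc1ccc(cc1)S(=O)(=O)N1CC1 | intermediate
6 | 1-bromo-2-iodobenzene | Brc1ccccc1I | starting material
7 | 7-bromo-1-tosylindoline | Cc1ccc(cc1)S(=O)(=O)N1CCc2cccc(Br)c21 | intermediate
8 | 7-bromo-1-tosylindole | Cc1ccc(cc1)S(=O)(=O)n1ccc2cccc(Br)c21 | intermediate
9 | 3,7-dibromo-1-tosylindole | Cc1ccc(cc1)S(=O)(=O)n1cc(Br)c2cccc(Br)c21 | intermediate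
10 | 3,7-dibromo-2-lithio-1-tosylindole | [Li]c1c(Br)c2cccc(Br)c2n1S(=O)(=O)c1ccc(C)cc1 | intermediate (not isolated)
11 | 2,3,7-tribromo-1-tosylindole | Cc1ccc(cc1)S(=O)(=O)n1c(Br)c(Br)c2cccc(Br)c21 | intermediate
12 | 2,3,7-tribromoindole | Brc1[nH]c2c(Br)cccc2c1Br | target

Total steps: 6. Longest linear sequence: 6 steps (1 to 12 through 5, 7, 8, 9 and 11).

Steps most likely to fail

Step 2. The catalyst may also insert into the C–Br bond of the substrate or of the product, a second molecule of aryl iodide may arylate the palladacycle, or the aziridine may oligomerise before it is intercepted. The fallback sets out from p-toluenesulfonyl chloride 2 and comes back at 8. 2-Bromonitrobenzene F1 is treated with CH2=CHMgBr (3 equiv, THF, −40 °C) in a Bartoli indole synthesis, for which an ortho-bromo nitroarene is a favourable substrate, to give 7-bromoindole F2. N-Sulfonylation of F2 with 2 (NaH, DMF, 0 °C) then gives 7-bromo-1-tosylindole 8, so that steps 1 to 3 are bypassed.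

Step 3. Hydride abstraction may be too slow, because the sulfonylated nitrogen, twisted by the neighbouring bromine, gives little assistance; the consequence would be incomplete conversion or degradation on prolonged heating. The fallback sets out from 7 and comes back at 8. Wohl–Ziegler bromination (N-bromosuccinimide, azobisisobutyronitrile, PhCF3, 80 °C) at the secondary benzylic C3 gives racemic 3,7-dibromo-1-tosylindoline F3. Elimination of HBr with DBU (THF, rt) then gives 8; bromination at C2 in place of C3 would eliminate to the same indole.

Step 5. Deprotonation may compete at C6 next to the C7 bromine or at the tosyl methyl group, and bromine may migrate in the 3-bromo-2-lithio species before it is trapped. The fallback reverses the order of the two halogenations; it sets out from 8 and comes back at 11. Lithiation of 8 (lithium diisopropylamide, THF, −78 °C) gives 7-bromo-2-lithio-1-tosylindole F4, which has no bromine next to the carbanion. Trapping with BrCCl2CCl2Br gives 2,7-dibromo-1-tosylindole F5, and electrophilic bromination at C3 (Br2, CH2Cl2, rt) gives 11.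

Further compounds
F1 | step 2 | 2-bromonitrobenzene | [O-][N+](=O)c1ccccc1Br
F2 | step 2 | 7-bromoindole | Brc1cccc2cc[nH]c12
F3 | step 3 | 3,7-dibromo-1-tosylindoline (racemic) | Cc1ccc(cc1)S(=O)(=O)N1CC(Br)c2cccc(Br)c21
F4 | step 5 | 7-bromo-2-lithio-1-tosylindole | [Li]c1cc2cccc(Br)c2n1S(=O)(=O)c1ccc(C)cc1
F5 | step 5 | 2,7-dibromo-1-tosylindole | Cc1ccc(cc1)S(=O)(=O)n1c(Br)cc2cccc(Br)c21
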